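Each half of the C2-symmetric 20-membered diolide is numbered C1 (ester carbonyl) to C9 (carbinol carbon), with C10 the CH2 on the oxazole. Everything rests on the C8–C9 disconnection. The feature exploited is that the C9 oxygen, C9, C8, C7, C6 and C5 fold into a six-membered pyran in which the syn C8-methyl/C9-oxygen pair is a cis-2,3 relationship. One catalytic enantioselective hetero-Diels–Alder reaction between an achiral 1-methoxypentadiene and an achiral aldehyde closes this ring, forms C8–C9, sets both stereocentres (hence all four of the dimer) and leaves C5 as a masked aldehyde. The pyran is later opened to an alkyne, which is extended, cyclodimerised and reduced to the Z,Z-dienoates.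

Key step: step 2

Assumption: the (1S,2R)-aminoindanol series of the chromium catalyst is taken to give the (8R,9R) adduct, by analogy with its sense of induction with 1-methoxybutadiene. Should the sense be opposite, the equally available (1R,2S) ligand is used.

Step 1
Reactants: 1 (E)-but-2-enal (crotonaldehyde)
Product: 2 (1E,3E)-1-methoxypenta-1,3-diene
Conditions: Ph3P(CH2OMe)Cl, KOtBu, Et2O, 0 °C to rt; distillation
Reagents that add atoms: (methoxymethyl)triphenylphosphonium chloride, COC[P+](c1ccccc1)(c1ccccc1)c1ccccc1.[Cl-]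
Why: Wittig olefination of an enal with the non-stabilised methoxymethylene ylide; the E geometry of the future C7=C8 bond is carried over from 1, and the new enol ether bond need not form selectively because only its E isomer can react in step 2.

Step 2
Reactants: 2 (1E,3E)-1-methoxypenta-1,3-diene (excess); 3 benzyl-protected aldehyde 3-(benzyloxy)propanal
Product: 4 all-cis dihydropyran acetal (2R,3R,6R)-2-[2-(benzyloxy)ethyl]-6-methoxy-3-methyl-3,6-dihydro-2H-pyran
Conditions: 5 mol % CrCl(C27H29NO2) [ligand: dianion of (1S,2R)-1-{[3-(1-adamantyl)-2-hydroxy-5-methylbenzylidene]amino}indan-2-ol], powdered 4 Å MS, neat, rt, 24–48 h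
Reagents that add atoms: none
Why: The aldehyde binds through oxygen to the Lewis-acidic trivalent chromium centre and undergoes a concerted, asynchronous [4+2] cycloaddition with the s-cis diene, in which C8 (diene C4, the nucleophilic end of the vinylogous enol ether) bonds to the carbonyl carbon C9 while the carbonyl oxygen bonds to C5 (diene C1). The closest known reaction type is the enantioselective hetero-Diels–Alder reaction of 1-methoxybutadiene with aliphatic aldehydes under this class of tridentate Schiff-base chromium catalysts. One ring is closed, the six-membered dihydropyran O–C9–C8–C7=C6–C5, by intermolecular [4+2] closure; of its two new σ-bonds only C8–C9 stays in the target, while O–C5 is a temporary bond given up in step 7. C9 is set by the ligand, which shields one face of the bound aldehyde; C8 follows from the E geometry of the C7=C8 diene bond together with the endo position of the aldehyde chain (methyl and chain cis, which is syn in the open chain); the acetal centre C5 follows from the 1E enol ether geometry and is erased later. The step needs regio-, endo- and facial selectivity, secured in turn by the methoxy donor, by the bulky catalyst taking the exo position, and by the chiral ligand. Any 1Z enol ether isomer cannot reach the s-cis conformation and stays behind as a volatile spectator.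

Step 3
Reactants: 4 all-cis dihydropyran acetal
Product: 5 alcohol 2-[(2R,3R,6R)-6-methoxy-3-methyloxan-2-yl]ethan-1-ol
Conditions: H2 (1 atm), Pd/C, EtOAc, rt
Reagents that add atoms: none
Why: Heterogeneous catalytic hydrogenation saturates the disubstituted C6=C7 bond and hydrogenolyses the benzyl ether in the same operation, while the neutral medium leaves the acetal and the three stereocentres untouched.

Step 4
Reactants: 5 alcohol
Product: 6 aldehyde 2-[(2R,3R,6R)-6-methoxy-3-methyloxan-2-yl]acetaldehyde
Conditions: TEMPO (10 mol %), PhI(OAc)2, CH2Cl2, rt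
Reagents that add atoms: none
Why: Oxoammonium (TEMPO) oxidation stops at the aldehyde and is mild enough for the acetal, and no stereocentre lies α to the new carbonyl group.

Step 5
Reactants: 6 aldehyde
Product: 8 oxazole acetal 5-{[(2R,3R,6R)-6-methoxy-3-methyloxan-2-yl]methyl}-1,3-oxazole, via 4-tosyloxazoline 7 (not isolated)
Conditions: TosMIC, K2CO3, MeOH, 65 °C
Reagents that add atoms: p-toluenesulfonylmethyl isocyanide (TosMIC), Cc1ccc(cc1)S(=O)(=O)C[N+]#[C-]
Why: van Leusen oxazole synthesis, in which the TosMIC anion adds to the aldehyde, the alkoxide closes onto the isocyanide carbon to give 7, and loss of p-toluenesulfinate aromatises it to the 5-substituted oxazole without involving C9.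

Step 6
Reactants: 8 oxazole acetal
Product: 9 lactol (5R,6R)-5-methyl-6-(1,3-oxazol-5-ylmethyl)oxan-2-ol (both anomers)
Conditions: 1 M aq. HCl, THF, rt; NaHCO3 work-up
Reagents that add atoms: water, O
Why: Acid-catalysed acetal hydrolysis through the cyclic oxocarbenium ion is easy for a 2-alkoxyoxane without electron-withdrawing neighbours, the weakly basic oxazole is only protonated reversibly, and the acetal centre becomes an anomeric mixture of no consequence.

Step 7
Reactants: 9 lactol
Product: 11 alkynol (2R,3R)-3-methyl-1-(1,3-oxazol-5-yl)hept-6-yn-2-ol, via open-chain hydroxy aldehyde 10 (not isolated)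
Conditions: dimethyl (1-diazo-2-oxopropyl)phosphonate, K2CO3, MeOH, rt
Reagents that add atoms: dimethyl (1-diazo-2-oxopropyl)phosphonate, COP(=O)(OC)C(=[N+]=[N-])C(C)=O
Why: Seyferth–Gilbert homologation in the Ohira–Bestmann modification intercepts the equilibrium share of open-chain aldehyde 10, so the pyran template is opened for good, C5 becomes an alkyne carbon, C4 is added and the C9 hydroxy group is freed without a protecting group.

Step 8
Reactants: 12 prop-2-yn-1-ol (propargyl alcohol)
Product: 14 (Z)-3-iodo-2-methylprop-2-en-1-ol, via cyclic vinylmagnesium alkoxide 13 (not isolated)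
Conditions: MeMgBr (3 equiv), CuI (10 mol %), THF, −10 °C to rt; then I2, −10 °C to rt
Reagents that add atoms: methylmagnesium bromide, C[Mg]Br; iodine, [I][I]
Why: Copper-catalysed, alkoxide-directed anti carbomagnesiation places methyl on C2 and magnesium on C3 inside the five-membered chelate 13, so iodinolysis with retention should give the Z iodide only.

Step 9
Reactants: 11 alkynol; 14 (Z)-3-iodo-2-methylprop-2-en-1-ol
Product: 15 enyne diol (2Z,8R,9R)-2,8-dimethyl-10-(1,3-oxazol-5-yl)dec-2-en-4-yne-1,9-diol
Conditions: PdCl2(PPh3)2 (3 mol %), CuI (6 mol %), Et3N, THF, rt, degassed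
Reagents that add atoms: none
Why: Sonogashira coupling proceeds at room temperature with retention of the vinyl iodide geometry and tolerates both free hydroxy groups and the oxazole.

Step 10
Reactants: 15 enyne diol
Product: 16 hydroxy enynal (2Z,8R,9R)-9-hydroxy-2,8-dimethyl-10-(1,3-oxazol-5-yl)dec-2-en-4-ynal
Conditions: MnO2 (excess), CH2Cl2, rt
Reagents that add atoms: none
Why: MnO2 oxidises only the allylic primary alcohol, leaves the isolated secondary C9 carbinol alone and preserves Z enal geometry; unlike a 2Z,4Z-dienal, the enynal cannot undergo oxa-electrocyclisation.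

Step 11
Reactants: 16 hydroxy enynal
Product: 17 seco acid (2Z,8R,9R)-9-hydroxy-2,8-dimethyl-10-(1,3-oxazol-5-yl)dec-2-en-4-ynoic acid
Conditions: NaClO2, NaH2PO4, 2-methyl-2-butene, t-BuOH–H2O, 0 °C to rt
Reagents that add atoms: sodium chlorite, [Na+].[O-]Cl=O
Why: Pinnick oxidation converts the enal into the acid under buffered conditions without touching the secondary alcohol, the enyne or the C2=C3 geometry, with 2-methyl-2-butene as chlorine scavenger.

Step 12
Reactants: 17 seco acid (two molecules)
Product: 21 bis-enyne 20-membered diolide, via monomer mixed anhydride 18 (not isolated), via linear dimer hydroxy acid 19 (not isolated), via dimer mixed anhydride 20 (not isolated)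
Conditions: MNBA (2-methyl-6-nitrobenzoic anhydride), DMAP, 4 Å MS, CH2Cl2 (about 10 mM in 17), rt
Reagents that add atoms: none
Why: Shiina esterification and macrolactonisation in one flask, in which head-to-tail esterification gives 19 and its closure to the 20-membered ring is the only unimolecular outlet, because the linear C3–C4≡C5–C6 unit forbids ring closure of a single unit; C9 keeps its configuration since only acyl C–O bonds are made.

Step 13
Reactants: 21 bis-enyne 20-membered diolide
Product: 22 target CNP0414419.1, the (2Z,4Z,8R,9R)-configured 20-membered diolide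
Conditions: Zn dust activated with Cu(OAc)2 and AgNO3, MeOH–H2O–THF, rt to 40 °C
Reagents that add atoms: none
Why: Boland-type reduction with activated zinc delivers two hydrogens syn to conjugated triple bonds only, so both enynes should become Z,Z-dienoates without over-reduction, ester cleavage or change at C2=C3.

Compound list
1 | (E)-but-2-enal (crotonaldehyde) | C/C=C/C=O | starting material
2 | (1E,3E)-1-methoxypenta-1,3-diene | C/C=C/C=C/OC | intermediate
3 | 3-(benzyloxy)propanal | O=CCCOCc1ccccc1 | starting material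
4 | (2R,3R,6R)-2-[2-(benzyloxy)ethyl]-6-methoxy-3-methyl-3,6-dihydro-2H-pyran (all-cis) | CO[C@H]1C=C[C@@H](C)[C@@H](CCOCc2ccccc2)O1 | intermediate
5 | 2-[(2R,3R,6R)-6-methoxy-3-methyloxan-2-yl]ethan-1-ol | CO[C@H]1CC[C@@H](C)[C@@H](CCO)O1 | intermediate
6 | 2-[(2R,3R,6R)-6-methoxy-3-methyloxan-2-yl]acetaldehyde | CO[C@H]1CC[C@@H](C)[C@@H](CC=O)O1 | intermediate
7 | 5-{[(2R,3R,6R)-6-methoxy-3-methyloxan-2-yl]methyl}-4-tosyl-4,5-dihydro-1,3-oxazole (not isolated) | CO[C@H]1CC[C@@H](C)[C@@H](CC2OC=NC2S(=O)(=O)c2ccc(C)cc2)O1 | intermediate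
8 | 5-{[(2R,3R,6R)-6-methoxy-3-methyloxan-2-yl]methyl}-1,3-oxazole | CO[C@H]1CC[C@@H](C)[C@@H](Cc2cnco2)O1 | intermediate
9 | (5R,6R)-5-methyl-6-(1,3-oxazol-5-ylmethyl)oxan-2-ol (both anomers) | OC1CC[C@@H](C)[C@@H](Cc2cnco2)O1 | intermediate
10 | (4R,5R)-5-hydroxy-4-methyl-6-(1,3-oxazol-5-yl)hexanal (not isolated) | O=CCC[C@@H](C)[C@@H](Cc1cnco1)O | intermediate
11 | (2R,3R)-3-methyl-1-(1,3-oxazol-5-yl)hept-6-yn-2-ol | C#CCC[C@@H](C)[C@@H](Cc1cnco1)O | intermediate
12 | prop-2-yn-1-ol | C#CCO | starting material
13 | 4-methyl-2,5-dihydro-1,2-oxamagnesole, cyclic vinylmagnesium alkoxide (not isolated) | CC1=C[Mg]OC1 | intermediate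
14 | (Z)-3-iodo-2-methylprop-2-en-1-ol | OC/C(C)=C\I | intermediate
15 | (2Z,8R,9R)-2,8-dimethyl-10-(1,3-oxazol-5-yl)dec-2-en-4-yne-1,9-diol | OC/C(C)=C\C#CCC[C@@H](C)[C@@H](Cc1cnco1)O | intermediate
16 | (2Z,8R,9R)-9-hydroxy-2,8-dimethyl-10-(1,3-oxazol-5-yl)dec-2-en-4-ynal | O=C/C(C)=C\C#CCC[C@@H](C)[C@@H](Cc1cnco1)O | intermediate
17 | (2Z,8R,9R)-9-hydroxy-2,8-dimethyl-10-(1,3-oxazol-5-yl)dec-2-en-4-ynoic acid | OC(=O)/C(C)=C\C#CCC[C@@H](C)[C@@H](Cc1cnco1)O | intermediate
18 | mixed anhydride of 17 and 2-methyl-6-nitrobenzoic acid (not isolated) | Cc1cccc([N+](=O)[O-])c1C(=O)OC(=O)/C(C)=C\C#CCC[C@@H](C)[C@@H](Cc1cnco1)O | intermediate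
19 | linear dimer: C9 ester of one unit of 17 with the acid of a second unit, free acid and free C9' hydroxy group (not isolated) | OC(=O)/C(C)=C\C#CCC[C@@H](C)[C@@H](Cc1cnco1)OC(=O)/C(C)=C\C#CCC[C@@H](C)[C@@H](Cc1cnco1)O | intermediate
20 | mixed anhydride of 19 and 2-methyl-6-nitrobenzoic acid (not isolated) | Cc1cccc([N+](=O)[O-])c1C(=O)OC(=O)/C(C)=C\C#CCC[C@@H](C)[C@@H](Cc1cnco1)OC(=O)/C(C)=C\C#CCC[C@@H](C)[C@@H](Cc1cnco1)O | intermediate
21 | C2-symmetric 20-membered diolide with two (2Z)-2-en-4-ynoate units | C/C1=C/C#CCC[C@@H](C)[C@@H](Cc2cnco2)OC(=O)/C(C)=C\C#CCC[C@@H](C)[C@@H](Cc2cnco2)OC1=O | intermediate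
22 | CNP0414419.1, C2-symmetric 20-membered diolide with two (2Z,4Z)-dienoate units, (8R,9R) in each half | C/C1=C/C=C\CC[C@@H](C)[C@@H](Cc2cnco2)OC(=O)/C(C)=C\C=C/CC[C@@H](C)[C@@H](Cc2cnco2)OC1=O | target

Total step count: 13. Longest linear sequence: 12 (steps 1–7 and 9–13).

**Risk A (step 12).** Chain growth to open oligomers may outrun ring closure. The C2=C3 bond may also isomerise from Z to E through reversible conjugate addition of DMAP to the activated enynoate. The fallback sets out from 16 and comes back at 19; it replaces the one-flask cyclodimerisation by a stepwise assembly in which the aldehyde serves as latent acid.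
- Hydroxy enynal 16 is silylated (TBSOTf, 2,6-lutidine, CH2Cl2, −78 °C) to the silyl ether aldehyde F1, and Pinnick oxidation gives the silyl ether acid F2.
- MNBA and DMAP convert F2, through its mixed anhydride F3, into the ester with a second portion of 16, the ester aldehyde F4.
- A second Pinnick oxidation gives the silylated linear dimer acid F5, and HF·pyridine in THF removes the silyl group to give 19, now isolated and purified.
- 19 alone is then added slowly to MNBA/DMAP at high dilution and closes to 21 as in step 12.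

**Risk B (step 2).** Turnover may be slow with a diene that carries one donor only and a substituent on its reacting terminus, and endo or facial selectivity may erode. The fallback sets out from 3 and comes back at 9. C8–C9 is still made in a ring-closing [4+2] step, but with a doubly activated diene followed by an oxygen transposition.
- The known enone (E)-1-methoxypent-1-en-3-one F6 is silylated (TMSOTf, Et3N) to the diene (1E,3Z)-1-methoxy-3-(trimethylsilyloxy)penta-1,3-diene F7.
- With 3 and the same chromium catalyst, F7 should give the silyl enol ether cycloadduct F8, which CF3CO2H converts into the cis-dihydropyranone F9.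
- Luche reduction (NaBH4, CeCl3·7H2O, MeOH) gives the allylic alcohol F10.
- Ferrier-type methanolysis (PPTS, MeOH) moves the double bond to C6=C7 and gives the 2,6-trans acetal F11, the acetal epimer of 4.
- F11 passes through the operations of steps 3 to 6 by way of the epimeric alcohol F12, the epimeric aldehyde F13, the epimeric tosyloxazoline F14 and the epimeric oxazole acetal F15. Hydrolysis erases the acetal centre and gives 9.

**Risk C (step 13).** One of the two triple bonds may be reduced incompletely, the lipophilic macrocycle may be wetted poorly by the aqueous medium, or over-reduction may give mixtures too similar to separate. The fallback sets out from 17 and comes back at 22. The reduction is moved in front of ring formation and changed in kind.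
- 17 is semihydrogenated (H2, Pd/CaCO3 poisoned with Pb(OAc)2, quinoline, EtOAc) to the (2Z,4Z)-dienoic hydroxy acid F16, a small polar monomer that can be purified.
- F16 is cyclodimerised with MNBA and DMAP through its mixed anhydride F17, the linear tetraene dimer F18 and the dimer mixed anhydride F19, which gives 22 directly.
- Since the alkyne lock is given up, a higher concentration is used in the first phase to disfavour ring closure of a single unit.

Further compounds
F1 | step 12 | (2Z,8R,9R)-9-(tert-butyldimethylsilyloxy)-2,8-dimethyl-10-(1,3-oxazol-5-yl)dec-2-en-4-ynal | O=C/C(C)=C\C#CCC[C@@H](C)[C@@H](Cc1cnco1)O[Si](C)(C)C(C)(C)C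
F2 | step 12 | (2Z,8R,9R)-9-(tert-butyldimethylsilyloxy)-2,8-dimethyl-10-(1,3-oxazol-5-yl)dec-2-en-4-ynoic acid | OC(=O)/C(C)=C\C#CCC[C@@H](C)[C@@H](Cc1cnco1)O[Si](C)(C)C(C)(C)C
F3 | step 12 | mixed anhydride of F2 and 2-methyl-6-nitrobenzoic acid | Cc1cccc([N+](=O)[O-])c1C(=O)OC(=O)/C(C)=C\C#CCC[C@@H](C)[C@@H](Cc1cnco1)O[Si](C)(C)C(C)(C)C
F4 | step 12 | C9 ester of 16 with F2 (ester aldehyde) | O=C/C(C)=C\C#CCC[C@@H](C)[C@@H](Cc1cnco1)OC(=O)/C(C)=C\C#CCC[C@@H](C)[C@@H](Cc1cnco1)O[Si](C)(C)C(C)(C)C
F5 | step 12 | tert-butyldimethylsilyl ether of 19 | OC(=O)/C(C)=C\C#CCC[C@@H](C)[C@@H](Cc1cnco1)OC(=O)/C(C)=C\C#CCC[C@@H](C)[C@@H](Cc1cnco1)O[Si](C)(C)C(C)(C)C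
F6 | step 2 | (E)-1-methoxypent-1-en-3-one | CCC(=O)/C=C/OC
F7 | step 2 | (1E,3Z)-1-methoxy-3-(trimethylsilyloxy)penta-1,3-diene | CO/C=C/C(O[Si](C)(C)C)=C/C
F8 | step 2 | (2R,3S,6R)-2-[2-(benzyloxy)ethyl]-6-methoxy-3-methyl-4-(trimethylsilyloxy)-3,6-dihydro-2H-pyran (all-cis) | CO[C@H]1C=C(O[Si](C)(C)C)[C@@H](C)[C@@H](CCOCc2ccccc2)O1
F9 | step 2 | (2R,3S)-2-[2-(benzyloxy)ethyl]-3-methyl-2,3-dihydro-4H-pyran-4-one | O=C1[C@@H](C)[C@@H](CCOCc2ccccc2)OC=C1
F10 | step 2 | (2R,3R)-2-[2-(benzyloxy)ethyl]-3-methyl-3,4-dihydro-2H-pyran-4-ol (carbinol configuration not relevant) | OC1[C@@H](C)[C@@H](CCOCc2ccccc2)OC=C1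
F11 | step 2 | (2R,3R,6S)-2-[2-(benzyloxy)ethyl]-6-methoxy-3-methyl-3,6-dihydro-2H-pyran | CO[C@@H]1C=C[C@@H](C)[C@@H](CCOCc2ccccc2)O1
F12 | step 2 | 2-[(2R,3R,6S)-6-methoxy-3-methyloxan-2-yl]ethan-1-ol | CO[C@@H]1CC[C@@H](C)[C@@H](CCO)O1
F13 | step 2 | 2-[(2R,3R,6S)-6-methoxy-3-methyloxan-2-yl]acetaldehyde | CO[C@@H]1CC[C@@H](C)[C@@H](CC=O)O1
F14 | step 2 | 5-{[(2R,3R,6S)-6-methoxy-3-methyloxan-2-yl]methyl}-4-tosyl-4,5-dihydro-1,3-oxazole | CO[C@@H]1CC[C@@H](C)[C@@H](CC2OC=NC2S(=O)(=O)c2ccc(C)cc2)O1
F15 | step 2 | 5-{[(2R,3R,6S)-6-methoxy-3-methyloxan-2-yl]methyl}-1,3-oxazole | CO[C@@H]1CC[C@@H](C)[C@@H](Cc2cnco2)O1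
F16 | step 13 | (2Z,4Z,8R,9R)-9-hydroxy-2,8-dimethyl-10-(1,3-oxazol-5-yl)deca-2,4-dienoic acid | OC(=O)/C(C)=C\C=C/CC[C@@H](C)[C@@H](Cc1cnco1)O
F17 | step 13 | mixed anhydride of F16 and 2-methyl-6-nitrobenzoic acid | Cc1cccc([N+](=O)[O-])c1C(=O)OC(=O)/C(C)=C\C=C/CC[C@@H](C)[C@@H](Cc1cnco1)O
F18 | step 13 | linear dimer of F16 (C9 ester, free acid and free C9' hydroxy group) | OC(=O)/C(C)=C\C=C/CC[C@@H](C)[C@@H](Cc1cnco1)OC(=O)/C(C)=C\C=C/CC[C@@H](C)[C@@H](Cc1cnco1)O
F19 | step 13 | mixed anhydride of F18 and 2-methyl-6-nitrobenzoic acid | Cc1cccc([N+](=O)[O-])c1C(=O)OC(=O)/C(C)=C\C=C/CC[C@@H](C)[C@@H](Cc1cnco1)OC(=O)/C(C)=C\C=C/CC[C@@H](C)[C@@H](Cc1cnco1)O
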